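**Plan**

1. Numbering: ring A = C1–C5 and C10; ring B = C5–C10 with the C8=C9 olefin; side chain C11–C18 on C9 (C18 = ester carbon).
2. Retrosynthetic cuts: first C14–C15 (alkenylzinc + alkenyl iodide 16), then C13–CH3 and C12–C13 (alkyne carbometalation, acetylide SN2), then C9–C10 together with one cyclopropane bond, so that C9, C11 and C12 come from an alkylidenecyclopropane made from a methyl ketone.
3. Enabling feature: the tetrasubstituted C8=C9 olefin of ring B with a CH2CH2 arm on C9 is the opened form of a spiro cyclopropylcarbinyl cation (C8 cationic, cyclopropane C9/C11/C12), and C10 is a tertiary cationic site next to the C5 stereocenter.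
4. Forward: all 13 carbons of (S)-α-ionone 1 become ring A, its three methyls and C6–C8 with the C8 methyl. Ring B is closed last by a cation–alkylidenecyclopropane cyclization with strain-release chloride opening. The chain is then joined through alkyne 9 and a diene coupling.
5. Stereochemistry: C5 comes from 1; C10 is set in the key step under control of C5 (trans fusion); C17 comes from hydroxy ester 10; both olefin geometries come from syn-carboalumination and Takai olefination and are kept in the coupling.

Key step: step 4

Assumption: enantiopure (S)-(−)-α-ionone is taken as purchasable (both antipodes are offered as fragrance standards); the carbon numbering of the plan is used throughout.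

**Route**

Step 1
Reactants: 1 (S)-α-ionone
Product: 3 (S)-dihydro-α-ionone [4-((1S)-2,6,6-trimethylcyclohex-2-en-1-yl)butan-2-one], via triethylsilyl enol ether 2 (not isolated)
Conditions: Et3SiH, RhCl(PPh3)3 (cat.), toluene, 50 °C; then K2CO3, MeOH, rt
Reagents that add atoms: none
Why: Rh-catalysed 1,4-hydrosilylation of the enone with a monohydrosilane and methanolysis of the silyl enol ether amount to a conjugate reduction that leaves the trisubstituted ring olefin and the C5 stereocenter untouched.

Step 2
Reactants: 3 (S)-dihydro-α-ionone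
Product: 4 hydroxy ketone [4-((1S)-2-hydroxy-2,6,6-trimethylcyclohexyl)butan-2-one; either configuration at the carbinol carbon]
Conditions: Co(acac)2 (cat.), PhSiH3, O2 (1 atm), THF, rt; then aq. Na2S2O3
Reagents that add atoms: dioxygen O=O
Why: Mukaiyama hydration (hydrogen atom transfer from a cobalt hydride to the less substituted olefin carbon, then capture of the tertiary radical by O2) installs the hydroxyl at the methyl-bearing ring carbon C10 as the later leaving group, and its configuration is irrelevant because C10 becomes planar in step 4.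

Step 3
Reactants: 4 hydroxy ketone
Product: 5 cyclopropylidene carbinol [(2S)-2-(3-cyclopropylidenebutyl)-1,3,3-trimethylcyclohexan-1-ol; either configuration at C1 of the cyclohexanol]
Conditions: c-C3H5PPh3Br (3.5 equiv), KOt-Bu (3.5 equiv), THF, 65 °C
Reagents that add atoms: cyclopropyltriphenylphosphonium bromide [Br-].C1CC1[P+](c1ccccc1)(c1ccccc1)c1ccccc1
Why: Wittig olefination with cyclopropylidenetriphenylphosphorane turns the methyl ketone into the alkylidenecyclopropane, the excess ylide compensating for deprotonation of the tertiary alcohol, and no stereocenter is formed.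

Step 4
Reactants: 5 cyclopropylidene carbinol
Product: 8 homoallylic chloride [(4aS,8aS)-1-(2-chloroethyl)-2,5,5,8a-tetramethyl-3,4,4a,5,6,7,8,8a-octahydronaphthalene], via tertiary cyclohexyl cation 6 (not isolated), via spiro cyclopropylcarbinyl cation 7 (not isolated)
Conditions: TiCl4 (2.5 equiv), 2,6-di-tert-butyl-4-methylpyridine (1.5 equiv), CH2Cl2, −78 → −30 °C; aq. NaHCO3
Reagents that add atoms: titanium tetrachloride Cl[Ti](Cl)(Cl)Cl
Why: Proposed new method: TiCl4 turns the tertiary carbinol into its chlorotitanate and ionises it to the tertiary cation 6 while the hindered pyridine traps every proton, so the cation is formed at C10 and nowhere else; its attack on the cyclopropylidene carbon (C9) of the tetrasubstituted olefin closes ring B in a 6-endo-trig cation–olefin cyclization and gives the bisected spiro cyclopropylcarbinyl cation 7, which chloride opens at a cyclopropane CH2 with release of ring strain to leave the C8=C9 olefin and the 2-chloroethyl arm. The closest known reaction types are the acid-induced closure of ionone-derived monocyclic dienes to trans-decalins, the Lewis-acid-mediated addition of carbon electrophiles to alkylidenecyclopropanes that ends in homoallylic halides, and the Julia cyclopropylcarbinyl-to-homoallyl rearrangement; their combination with a tertiary cation as the electrophile is not documented. The new quaternary stereocenter C10 is controlled by C5: the tether leaves C5 equatorially and bonds through a chair-like transition state for ring B, so the new bond forms trans to the C5–C6 bond and the angular methyl ends anti to H5 (trans fusion). Chemoselectivity (ionisation versus electrophilic opening of the alkylidenecyclopropane) rests on the aprotic Lewis acid plus proton trap, regioselectivity of attack (ring carbon, not exocyclic carbon) on the fact that only this mode gives a cyclopropylcarbinyl and not a cyclopropyl cation, and the position of the new olefin on reversible chloride capture at the tertiary centre, which funnels the material to the strain-free primary chloride.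

Step 5
Reactants: 8 homoallylic chloride
Product: 9 terminal alkyne [(4aS,8aS)-1-(but-3-yn-1-yl)-2,5,5,8a-tetramethyl-3,4,4a,5,6,7,8,8a-octahydronaphthalene]
Conditions: LiC≡CH·H2NCH2CH2NH2 (3 equiv), NaI (cat.), DMSO, rt
Reagents that add atoms: lithium acetylide–ethylenediamine complex [Li+].[C-]#C.NCCN
Why: SN2 alkylation of acetylide by the primary chloride (through the iodide formed in situ, a Finkelstein-assisted substitution) in DMSO is the standard route to a terminal alkyne, and the hindered tetrasubstituted olefin and the stereocenters are not involved.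

Step 6
Reactants: 10 methyl (S)-3-hydroxy-2-methylpropanoate
Product: 11 methyl (S)-3-((tert-butyldimethylsilyl)oxy)-2-methylpropanoate
Conditions: TBSCl, imidazole, DMF, rt
Reagents that add atoms: tert-butyldimethylsilyl chloride CC(C)(C)[Si](C)(C)Cl
Why: Standard silylation of the primary alcohol protects it through the reduction and olefination.

Step 7
Reactants: 11 methyl (S)-3-((tert-butyldimethylsilyl)oxy)-2-methylpropanoate
Product: 12 (S)-3-((tert-butyldimethylsilyl)oxy)-2-methylpropanal
Conditions: i-Bu2AlH (1.1 equiv), CH2Cl2, −78 °C; MeOH, then aq. potassium sodium tartrate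
Reagents that add atoms: none
Why: Partial reduction of the ester with i-Bu2AlH at −78 °C stops at the aldehyde through the tetrahedral aluminate, and the aldehyde is used crude to avoid epimerisation.

Step 8
Reactants: 12 (S)-3-((tert-butyldimethylsilyl)oxy)-2-methylpropanal
Product: 13 tert-butyl(((2R,3E)-4-iodo-2-methylbut-3-en-1-yl)oxy)dimethylsilane
Conditions: CrCl2 (6 equiv), CHI3 (2 equiv), THF/1,4-dioxane, 0 °C → rt
Reagents that add atoms: iodoform IC(I)I
Why: Takai olefination, in which the geminal dichromium species from CHI3 and CrCl2 adds to the aldehyde and eliminates to the (E)-iodoalkene under conditions that do not epimerise the α-stereocenter.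

Step 9
Reactants: 13 tert-butyl(((2R,3E)-4-iodo-2-methylbut-3-en-1-yl)oxy)dimethylsilane
Product: 14 (2R,3E)-4-iodo-2-methylbut-3-en-1-ol
Conditions: HF·pyridine, THF, 0 °C → rt
Reagents that add atoms: none
Why: Fluoride-mediated desilylation cleaves the silyl ether without touching the iodoalkene or the stereocenter.

Step 10
Reactants: 14 (2R,3E)-4-iodo-2-methylbut-3-en-1-ol
Product: 15 (2R,3E)-4-iodo-2-methylbut-3-enoic acid
Conditions: TEMPO (cat.), NaOCl (cat.), NaClO2, MeCN/pH 6.7 phosphate buffer, 35 °C
Reagents that add atoms: sodium chlorite [Na+].[O-]Cl=O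
Why: Oxoammonium-catalysed oxidation to the aldehyde with immediate chlorite oxidation to the acid at near-neutral pH (a one-pot alcohol-to-acid oxidation of the Pinnick type) avoids enolisation of the α-stereogenic β,γ-unsaturated aldehyde.

Step 11
Reactants: 15 (2R,3E)-4-iodo-2-methylbut-3-enoic acid
Product: 16 methyl (2R,3E)-4-iodo-2-methylbut-3-enoate
Conditions: Me3SiCHN2, MeOH/toluene, 0 °C
Reagents that add atoms: (trimethylsilyl)diazomethane C[Si](C)(C)C=[N+]=[N-]
Why: Esterification by diazomethane generated in situ from Me3SiCHN2 and MeOH is base-free, so the α-stereocenter and the β,γ-olefin position are kept.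

Step 12
Reactants: 9 terminal alkyne, 16 methyl (2R,3E)-4-iodo-2-methylbut-3-enoate
Product: 19 methyl (2R,3E,5E)-2,6-dimethyl-8-((4aS,8aS)-2,5,5,8a-tetramethyl-3,4,4a,5,6,7,8,8a-octahydronaphthalen-1-yl)octa-3,5-dienoate, via alkenyldimethylalane 17 (not isolated), via alkenylzinc chloride 18 (not isolated)
Conditions: AlMe3 (2.5 equiv), Cp2ZrCl2 (0.25 equiv), CH2Cl2, 0 °C → rt; volatiles removed in vacuo; ZnCl2, THF; then 16, Pd(PPh3)4 (5 mol %), rt
Reagents that add atoms: trimethylaluminium C[Al](C)C
Why: Zr-catalysed syn-carboalumination of the terminal alkyne (methyl to the internal carbon, aluminium to the terminus) gives the (E)-alkenylalane 17, and transmetalation to zinc followed by Pd-catalysed Negishi coupling with retention at both alkenyl carbons should give the (3E,5E)-diene under non-basic conditions that leave the ester α-stereocenter and the ring olefin untouched.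

**Compound list**

1 | (S)-α-ionone [(3E)-4-((1S)-2,6,6-trimethylcyclohex-2-en-1-yl)but-3-en-2-one] | CC(=O)/C=C/[C@@H]1C(C)=CCCC1(C)C | starting material
2 | triethylsilyl enol ether [triethyl((4-((1S)-2,6,6-trimethylcyclohex-2-en-1-yl)but-2-en-2-yl)oxy)silane; enol ether geometry not defined; not isolated] | CC(O[Si](CC)(CC)CC)=CC[C@@H]1C(C)=CCCC1(C)C | intermediate
3 | (S)-dihydro-α-ionone [4-((1S)-2,6,6-trimethylcyclohex-2-en-1-yl)butan-2-one] | CC(=O)CC[C@@H]1C(C)=CCCC1(C)C | intermediate
4 | hydroxy ketone [4-((1S)-2-hydroxy-2,6,6-trimethylcyclohexyl)butan-2-one; carbinol epimers] | CC(=O)CC[C@@H]1C(C)(O)CCCC1(C)C | intermediate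
5 | cyclopropylidene carbinol [(2S)-2-(3-cyclopropylidenebutyl)-1,3,3-trimethylcyclohexan-1-ol; carbinol epimers] | CC(CC[C@@H]1C(C)(O)CCCC1(C)C)=C1CC1 | intermediate
6 | tertiary cyclohexyl cation [2-(3-cyclopropylidenebutyl)-1,3,3-trimethylcyclohexan-1-ylium, ring CH configured as in 5; not isolated] | C[C+]1CCCC(C)(C)[C@@H]1CCC(C)=C1CC1 | intermediate
7 | spiro cyclopropylcarbinyl cation [trans-fused 2,5,5,8a-tetramethyloctahydrospiro(naphthalene-1,1'-cyclopropan)-2-ylium, ring fusion as in 8; not isolated] | C[C+]1CC[C@H]2C(C)(C)CCC[C@]2(C)C13CC3 | intermediate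
8 | homoallylic chloride [(4aS,8aS)-1-(2-chloroethyl)-2,5,5,8a-tetramethyl-3,4,4a,5,6,7,8,8a-octahydronaphthalene] | ClCCC1=C(C)CC[C@H]2C(C)(C)CCC[C@]12C | intermediate
9 | terminal alkyne [(4aS,8aS)-1-(but-3-yn-1-yl)-2,5,5,8a-tetramethyl-3,4,4a,5,6,7,8,8a-octahydronaphthalene] | C#CCCC1=C(C)CC[C@H]2C(C)(C)CCC[C@]12C | intermediate
10 | methyl (S)-3-hydroxy-2-methylpropanoate | COC(=O)[C@@H](C)CO | starting material
11 | methyl (S)-3-((tert-butyldimethylsilyl)oxy)-2-methylpropanoate | COC(=O)[C@@H](C)CO[Si](C)(C)C(C)(C)C | intermediate
12 | (S)-3-((tert-butyldimethylsilyl)oxy)-2-methylpropanal | O=C[C@@H](C)CO[Si](C)(C)C(C)(C)C | intermediate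
13 | tert-butyl(((2R,3E)-4-iodo-2-methylbut-3-en-1-yl)oxy)dimethylsilane | I/C=C/[C@@H](C)CO[Si](C)(C)C(C)(C)C | intermediate
14 | (2R,3E)-4-iodo-2-methylbut-3-en-1-ol | I/C=C/[C@@H](C)CO | intermediate
15 | (2R,3E)-4-iodo-2-methylbut-3-enoic acid | I/C=C/[C@@H](C)C(=O)O | intermediate
16 | methyl (2R,3E)-4-iodo-2-methylbut-3-enoate | I/C=C/[C@@H](C)C(=O)OC | intermediate
17 | alkenyldimethylalane [dimethyl((1E)-2-methyl-4-((4aS,8aS)-2,5,5,8a-tetramethyl-3,4,4a,5,6,7,8,8a-octahydronaphthalen-1-yl)but-1-en-1-yl)alumane; not isolated] | C[Al](C)/C=C(\C)CCC1=C(C)CC[C@H]2C(C)(C)CCC[C@]12C | intermediate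
18 | alkenylzinc chloride [chloro((1E)-2-methyl-4-((4aS,8aS)-2,5,5,8a-tetramethyl-3,4,4a,5,6,7,8,8a-octahydronaphthalen-1-yl)but-1-en-1-yl)zinc; not isolated] | Cl[Zn]/C=C(\C)CCC1=C(C)CC[C@H]2C(C)(C)CCC[C@]12C | intermediate
19 | methyl (2R,3E,5E)-2,6-dimethyl-8-((4aS,8aS)-2,5,5,8a-tetramethyl-3,4,4a,5,6,7,8,8a-octahydronaphthalen-1-yl)octa-3,5-dienoate | COC(=O)[C@H](C)/C=C/C=C(\C)CCC1=C(C)CC[C@H]2C(C)(C)CCC[C@]12C | target

**Step count and risks**

Total step count: 12. Longest linear sequence: 7 steps (steps 6–11 and 12, from 10); the terpene branch from 1 is 6 steps (steps 1–5 and 12).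

Steps most likely to fail:

1. Step 4 (Proposed new method). What may go wrong: electrophilic ring opening of the alkylidenecyclopropane before ring B closes, proton loss from the tertiary cation, or ring expansion of the cyclopropylcarbinyl cation in competition with chloride opening.

2. Step 5. What may go wrong: base-induced elimination of hydrogen chloride toward the allylic hydrogens (E2) outrunning substitution. Fallback by polarity reversal at the terminal carbon, setting out from 8 and coming back at 9: magnesium insertion into 8 (Mg, THF, reflux) should give the homoallyl Grignard reagent F1. CuCl2-catalysed coupling of F1 with (bromoethynyl)triisopropylsilane in THF should give the silyl alkyne F2. Bu4NF in THF should then free alkyne 9.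

3. Step 12. What may go wrong: loss of configuration at the ester α-carbon, migration of the C3=C4 olefin into conjugation, or methyl transfer from aluminium to the ester during the coupling. Fallback that moves the oxidation-state adjustment behind the coupling, setting out from 9 and 13 and coming back at 19: the same carboalumination/ZnCl2/Pd(PPh3)4 sequence run with silyl ether iodide 13, which carries neither an ester nor an acidic α-hydrogen, should give the silyl ether F3. HF·pyridine should give the alcohol F4. TEMPO (cat.) with PhI(OAc)2 in aqueous MeCN should give the acid F5. Me3SiCHN2 in MeOH/toluene should then give 19.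

**Further compounds**

F1 | step 5 | chloro(2-((4aS,8aS)-2,5,5,8a-tetramethyl-3,4,4a,5,6,7,8,8a-octahydronaphthalen-1-yl)ethyl)magnesium | Cl[Mg]CCC1=C(C)CC[C@H]2C(C)(C)CCC[C@]12C
F2 | step 5 | triisopropyl(4-((4aS,8aS)-2,5,5,8a-tetramethyl-3,4,4a,5,6,7,8,8a-octahydronaphthalen-1-yl)but-1-yn-1-yl)silane | CC(C)[Si](C#CCCC1=C(C)CC[C@H]2C(C)(C)CCC[C@]12C)(C(C)C)C(C)C
F3 | step 12 | tert-butyl(((2R,3E,5E)-2,6-dimethyl-8-((4aS,8aS)-2,5,5,8a-tetramethyl-3,4,4a,5,6,7,8,8a-octahydronaphthalen-1-yl)octa-3,5-dien-1-yl)oxy)dimethylsilane | CC(C)(C)[Si](C)(C)OC[C@H](C)/C=C/C=C(\C)CCC1=C(C)CC[C@H]2C(C)(C)CCC[C@]12C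
F4 | step 12 | (2R,3E,5E)-2,6-dimethyl-8-((4aS,8aS)-2,5,5,8a-tetramethyl-3,4,4a,5,6,7,8,8a-octahydronaphthalen-1-yl)octa-3,5-dien-1-ol | OC[C@H](C)/C=C/C=C(\C)CCC1=C(C)CC[C@H]2C(C)(C)CCC[C@]12C
F5 | step 12 | (2R,3E,5E)-2,6-dimethyl-8-((4aS,8aS)-2,5,5,8a-tetramethyl-3,4,4a,5,6,7,8,8a-octahydronaphthalen-1-yl)octa-3,5-dienoic acid | OC(=O)[C@H](C)/C=C/C=C(\C)CCC1=C(C)CC[C@H]2C(C)(C)CCC[C@]12C
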